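Share the monomer out evenly first, and only then ask how fast it gets there.

    free monomer + initiator → living end + monomer in chains (k1 = 10.2 /M/s)
    free monomer + living end → monomer in chains + living end, rate k2*[living end]*[free monomer] (k2 = 3.08 /M/s)
    living end + transfer agent → dead chain (k3 = 2.24 /M/s)
    free monomer → uncatalysed product (k4 = 5.00 × 10⁻⁴ /s)
    protic impurity + free monomer → quenched substrate (k5 = 68.8 /M/s)

free monomer 0.40 M; transfer agent 0.0120 M; protic impurity 0.0200 M; initiator 25 mM; time 40 s

- the average divides the monomer in chains by the number of chains begun, living and dead together
- run time (flask): 40 s

1. average number of monomer units in a chain (chains begun, living or dead) at 40 s
2. part of the free monomer that has reacted at 40 s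

In this flask the protic impurity has a half-life of 0.0252 s against the charged free monomer and the initiator 0.170 s, both much shorter than the time. So I count each initiator as one chain begun and each impurity as one monomer lost, which leaves 0.355 M free. Dividing the monomer charged less the impurity charge by the initiator charge gives 15.2 units per chain. This is the even share, the statistical zero of my scale: the average chain once the spared monomer sits in chains. Each free monomer still present lowers the average from there.

Next I hold the living ends at the initiator charge, which makes monomer loss pseudo-first-order. That leaves 0.0163 M free and an average of 14.5.

The weak link is that constant: the living end's half-life by transfer, with the transfer agent as charged, is 26 s, shorter than the time. Reforged, living end minus transfer agent stays at 0.0130 M, and second-order integration leaves 0.00229 M of transfer agent. The time integral of the living end is then 0.740 M·s. Free monomer falls to 0.0364 M; I leave the uncatalysed step out of this, its constant being much smaller than propagation's pace at the lowest living-end level I reckon with. I commit to 13.7 units and 90.9% reacted.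

The forecast gives 13.7 and 91%, “with the uncatalysed loss negligible”.

The flask gives 13.7 and 91.0%; its chain length is 90.1% of the even share. At 8.72 s free monomer's half-life by propagation is 11 s, shorter than the time, while its uncatalysed half-life at 40.0 s is 23 min, longer than the time. At 40.0 s monomer in chains holds 85.3% of the free monomer charged. In a neighbour flask charged with 0.0063 M of initiator, the even share is 60.3. Its computed chains reach 24.2, 40.1% of that share, with 44.5% reacted.

All constants are invented; the rest is arithmetic.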